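**Strategy.** The cyclohexa-2,5-diene ring (C1 carries the ring acetate, C2 the side chain, C4 the hydroxyl, C6 the methoxy group) is assembled as a formal [4+2] union of an open-chain C2–C5 fragment with the C6–C1 unit of 2-methoxyacrolein. In one flask, an asymmetric Nozaki–Hiyama–Kishi addition of a (Z)-alkenyl iodide to the aldehyde forms the C2–C1 bond and the C1 carbinol, and ring-closing metathesis of the resulting 1,4,7-triene forms the C5=C6 enol ether bond. The step exploits that C1 is an allylic carbinol attached to the alkene carbon C2 and that C6 is an enol ether carbon. The precursor is an iodo dienol silyl ether.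

Key step: step 7

Remark: ring atoms are numbered as in the systematic name of the target; racemic pent-1-en-4-yn-3-ol and methoxyacetaldehyde are taken as commercial. The two bond-forming events of step 7 are run in sequence in one flask without isolation.

Step 1
Reactants: 1 (R)-epichlorohydrin; 2 dodecylmagnesium bromide
Product: 4 (R)-2-tridecyloxirane, via chlorohydrin 3 (not isolated)
Conditions: CuI (cat.), THF, −40 to 0 °C; H2O; then NaOH, Et2O/H2O, rt
Reagents that add atoms: none
Why: Copper-catalysed Grignard opening of the epoxide at its CH2 carbon and base-induced Williamson closure of the chlorohydrin should give the chain-extended epoxide with the stereocentre carried over unchanged, because no bond to it is broken.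

Step 2
Reactants: 5 racemic pent-1-en-4-yn-3-ol
Product: 6 (S)-pent-1-en-4-yn-3-ol
Conditions: Ti(OiPr)4, diisopropyl L-(+)-tartrate, t-BuOOH (0.6 equiv), 4 Å molecular sieves, CH2Cl2, −20 °C
Reagents that add atoms: none
Why: Sharpless kinetic resolution, in which the titanium tartrate complex should epoxidise the (R)-alcohol faster so that the (S)-alcohol is recovered enriched past half conversion, the configuration being set by the reagent.

Step 3
Reactants: 6 (S)-pent-1-en-4-yn-3-ol
Product: 7 (S)-3-(tert-butyldimethylsilyloxy)pent-1-en-4-yne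
Conditions: TBSCl, imidazole, DMF, 0 °C to rt
Reagents that add atoms: tert-butyldimethylsilyl chloride, CC(C)(C)[Si](C)(C)Cl
Why: Imidazole-promoted silylation of the secondary alcohol leaves the stereocentre untouched and gives an ether that should survive the organolithium, tin hydride, chromium and ruthenium steps.

Step 4
Reactants: 7 (S)-3-(tert-butyldimethylsilyloxy)pent-1-en-4-yne; 4 (R)-2-tridecyloxirane
Product: 8 (3S,7R)-3-(tert-butyldimethylsilyloxy)icos-1-en-4-yn-7-ol
Conditions: n-BuLi, THF, −78 °C; then 4, DMPU, −78 °C to rt; H2O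
Reagents that add atoms: none
Why: SN2 opening of the terminal epoxide at its CH2 carbon by the lithium acetylide should give the homopropargylic alcohol with both stereocentres untouched.

Step 5
Reactants: 8 (3S,7R)-3-(tert-butyldimethylsilyloxy)icos-1-en-4-yn-7-ol
Product: 10 (3S,4Z,7R)-3-(tert-butyldimethylsilyloxy)-5-iodoicosa-1,4-dien-7-ol, via alkenylstannane 9 (not isolated)
Conditions: Bu3SnH, [(C5Me5)RuCl]4 (cat.), CH2Cl2, rt; then I2, CH2Cl2, −78 to 0 °C
Reagents that add atoms: iodine, [I][I]; tributyltin hydride, CCCC[SnH](CCCC)CCCC (its tin stays only in 9)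
Why: Ruthenium-catalysed trans-hydrostannation of the internal alkyne, with the free homopropargylic hydroxyl steering tin to the proximal alkyne carbon by hydrogen bonding to the chloride ligand, followed by tin–iodine exchange with retention should give the alkenyl iodide with iodine cis to the siloxy-bearing carbon.

Step 6
Reactants: 11 methoxyacetaldehyde
Product: 12 2-methoxyacrolein (2-methoxyprop-2-enal)
Conditions: aqueous formaldehyde, pyrrolidine (cat.), propanoic acid (cat.), i-PrOH, 45 °C
Reagents that add atoms: formaldehyde, C=O
Why: Amine-catalysed Mannich condensation with formaldehyde followed by elimination of the amine (α-methylenation of an aldehyde) should give the 2-substituted acrolein.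

Step 7
Reactants: 10 (3S,4Z,7R)-3-(tert-butyldimethylsilyloxy)-5-iodoicosa-1,4-dien-7-ol; 12 2-methoxyacrolein
Product: 14 (1S,4R)-4-(tert-butyldimethylsilyloxy)-2-[(2R)-2-hydroxypentadecyl]-6-methoxycyclohexa-2,5-dien-1-ol, via trienediol 13 (not isolated)
Conditions: CrCl2, NiCl2 (cat.), (S)-N-[2-(4-isopropyl-4,5-dihydrooxazol-2-yl)-6-methylphenyl]methanesulfonamide, Et3N, THF, rt; filtration through basic Al2O3 and solvent exchange to CH2Cl2 without isolation; then second-generation Grubbs catalyst (cat.), 1,4-benzoquinone (cat.), 40 °C
Reagents that add atoms: none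
Why: Zerovalent nickel formed in situ inserts into the carbon–iodine bond of 10, the alkenyl group passes to chromium with retention of the double-bond geometry and adds 1,2 to the aldehyde of 12 to make the C2–C1 bond, after which the ruthenium alkylidene starts at the monosubstituted vinyl group of 13 and closes onto the 1-methoxyvinyl group to make the C5=C6 bond with loss of ethene. The closest known reaction types are the asymmetric Nozaki–Hiyama–Kishi alkenylation of aldehydes and the ring-closing metathesis of enol ethers, here run in sequence in one flask. The only ring formed is the six-membered carbocycle, closed by metathesis between the two terminal alkenes that are held cis on the C2=C3 double bond. The new C1 stereocentre is set by the chiral sulfonamide bound to trivalent chromium (reagent control, ligand enantiomer chosen to give 1S, which places O1 cis to O4), since the C4 centre is too remote to steer the addition. The step needs 1,2- over 1,4-addition, which the oxophilic chromium reagent secures, and metathesis of only the two terminal alkenes, which the trisubstituted C2=C3 bond and the neutral medium (benzoquinone against double-bond migration and aromatisation) secure.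

Step 8
Reactants: 14 (1S,4R)-4-(tert-butyldimethylsilyloxy)-2-[(2R)-2-hydroxypentadecyl]-6-methoxycyclohexa-2,5-dien-1-ol
Product: 15 (1S,4R)-2-[(2R)-2-acetoxypentadecyl]-4-(tert-butyldimethylsilyloxy)-6-methoxycyclohexa-2,5-dien-1-yl acetate
Conditions: Ac2O, pyridine, DMAP (cat.), CH2Cl2, 0 °C
Reagents that add atoms: acetic anhydride, CC(=O)OC(C)=O
Why: DMAP-catalysed acylation of the two secondary hydroxyls under basic, non-ionising conditions should give the diacetate without touching the stereocentres or the acid-sensitive enol ether.

Step 9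
Reactants: 15 (1S,4R)-2-[(2R)-2-acetoxypentadecyl]-4-(tert-butyldimethylsilyloxy)-6-methoxycyclohexa-2,5-dien-1-yl acetate
Product: 16 (1S,4R)-2-[(2R)-2-acetoxypentadecyl]-4-hydroxy-6-methoxycyclohexa-2,5-dien-1-yl acetate (CNP0123936.1)
Conditions: Bu4NF, AcOH, THF, 0 °C
Reagents that add atoms: none
Why: Fluoride cleaves the silicon–oxygen bond, and buffering with acetic acid should suppress acetyl migration between the cis oxygens on C1 and C4 and base-induced loss of acetic acid that would aromatise the ring.

**Compound list**

1 | (R)-epichlorohydrin | ClC[C@H]1CO1 | starting material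
2 | dodecylmagnesium bromide | CCCCCCCCCCCC[Mg]Br | starting material
3 | (R)-1-chloropentadecan-2-ol | ClC[C@H](O)CCCCCCCCCCCCC | intermediate
4 | (R)-2-tridecyloxirane | CCCCCCCCCCCCC[C@@H]1CO1 | intermediate
5 | racemic pent-1-en-4-yn-3-ol | C#CC(O)C=C | starting material
6 | (S)-pent-1-en-4-yn-3-ol | C#C[C@@H](O)C=C | intermediate
7 | (S)-3-(tert-butyldimethylsilyloxy)pent-1-en-4-yne | C#C[C@@H](O[Si](C)(C)C(C)(C)C)C=C | intermediate
8 | (3S,7R)-3-(tert-butyldimethylsilyloxy)icos-1-en-4-yn-7-ol | CCCCCCCCCCCCC[C@@H](O)CC#C[C@@H](O[Si](C)(C)C(C)(C)C)C=C | intermediate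
9 | (3S,4Z,7R)-3-(tert-butyldimethylsilyloxy)-5-(tributylstannyl)icosa-1,4-dien-7-ol | CCCCCCCCCCCCC[C@@H](O)C/C(=C/[C@@H](O[Si](C)(C)C(C)(C)C)C=C)[Sn](CCCC)(CCCC)CCCC | intermediate
10 | (3S,4Z,7R)-3-(tert-butyldimethylsilyloxy)-5-iodoicosa-1,4-dien-7-ol | CCCCCCCCCCCCC[C@@H](O)C/C(I)=C/[C@@H](O[Si](C)(C)C(C)(C)C)C=C | intermediate
11 | methoxyacetaldehyde | COCC=O | starting material
12 | 2-methoxyacrolein | C=C(OC)C=O | intermediate
13 | (3S,4Z,7R)-3-(tert-butyldimethylsilyloxy)-5-[(1S)-1-hydroxy-2-methoxyprop-2-en-1-yl]icosa-1,4-dien-7-ol | CCCCCCCCCCCCC[C@@H](O)C/C(=C/[C@@H](O[Si](C)(C)C(C)(C)C)C=C)[C@H](O)C(OC)=C | intermediate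
14 | (1S,4R)-4-(tert-butyldimethylsilyloxy)-2-[(2R)-2-hydroxypentadecyl]-6-methoxycyclohexa-2,5-dien-1-ol | CCCCCCCCCCCCC[C@@H](O)CC1=C[C@@H](O[Si](C)(C)C(C)(C)C)C=C(OC)[C@H]1O | intermediate
15 | (1S,4R)-2-[(2R)-2-acetoxypentadecyl]-4-(tert-butyldimethylsilyloxy)-6-methoxycyclohexa-2,5-dien-1-yl acetate | CCCCCCCCCCCCC[C@H](CC1=C[C@@H](O[Si](C)(C)C(C)(C)C)C=C(OC)[C@H]1OC(C)=O)OC(C)=O | intermediate
16 | (1S,4R)-2-[(2R)-2-acetoxypentadecyl]-4-hydroxy-6-methoxycyclohexa-2,5-dien-1-yl acetate | CCCCCCCCCCCCC[C@H](CC1=C[C@@H](O)C=C(OC)[C@H]1OC(C)=O)OC(C)=O | target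

Total step count: 9
Longest linear sequence: 7 steps (steps 2, 3, 4, 5, 7, 8, 9)

**Steps most likely to fail**

1. Step 7. What may go wrong: poor facial selectivity in the carbonyl addition, because the chromium complex must override a distant stereocentre, and loss of metathesis activity or double-bond migration caused by chromium residues carried into the second stage. The fallback sets out from 10 and 12 and comes back at 14. The coupling is run without the chiral ligand (CrCl2, NiCl2 cat., DMSO) and the adduct is isolated as the mixture of epimers at the new carbinol centre, (3S,4Z,7R)-3-(tert-butyldimethylsilyloxy)-5-(1-hydroxy-2-methoxyprop-2-en-1-yl)icosa-1,4-dien-7-ol F1. Selective oxidation of the bis-allylic alcohol with MnO2 gives the cross-conjugated dienone (3S,4Z,7R)-3-(tert-butyldimethylsilyloxy)-7-hydroxy-5-(2-methoxyprop-2-enoyl)icosa-1,4-diene F2. Corey–Bakshi–Shibata reduction with 2-methyl-CBS-oxazaborolidine (enantiomer chosen to give the 1S carbinol) and catecholborane, in which the chain-bearing alkenyl group should act as the large substituent, gives 13 as one epimer. Isolated 13 is then closed separately with the second-generation Grubbs catalyst in CH2Cl2 to 14.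

2. Step 5. What may go wrong: delivery of tin to the distal alkyne carbon, or competing reaction of the ruthenium hydride with the neighbouring vinyl group. The fallback sets out from 8 and comes back at 10. Hydroxyl-directed trans-hydroalumination with NaAlH2(OCH2CH2OCH3)2 in THF, in which the homopropargylic alkoxide holds aluminium on the proximal alkyne carbon and hydride adds anti, gives the five-membered cyclic sodium alkenylalanate F3. Iodinolysis of its aluminium–carbon bond with I2 at −78 °C gives 10 directly.

3. Step 2. What may go wrong: too small a rate difference between the two enantiomers, because the ethynyl group is sterically small, and loss of the volatile alcohol on recovery. The fallback sets out from commercial acrolein and ethynyltrimethylsilane and comes back at 7. Addition of lithium (trimethylsilyl)acetylide to acrolein gives racemic 5-(trimethylsilyl)pent-1-en-4-yn-3-ol F4. Lipase-catalysed acylation (Burkholderia cepacia lipase, vinyl acetate, hexane), in which the large silylethynyl group should lead the enzyme to acylate the (R)-alcohol, leaves (S)-5-(trimethylsilyl)pent-1-en-4-yn-3-ol F5. Silylation with TBSCl and imidazole gives (S)-3-(tert-butyldimethylsilyloxy)-5-(trimethylsilyl)pent-1-en-4-yne F6, and K2CO3 in methanol removes only the alkynyl silyl group to give 7.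

Further compounds

F1 | step 7 | (3S,4Z,7R)-3-(tert-butyldimethylsilyloxy)-5-(1-hydroxy-2-methoxyprop-2-en-1-yl)icosa-1,4-dien-7-ol, mixture of carbinol epimers | CCCCCCCCCCCCC[C@@H](O)C/C(=C/[C@@H](O[Si](C)(C)C(C)(C)C)C=C)C(O)C(OC)=C
F2 | step 7 | (3S,4Z,7R)-3-(tert-butyldimethylsilyloxy)-7-hydroxy-5-(2-methoxyprop-2-enoyl)icosa-1,4-diene | CCCCCCCCCCCCC[C@@H](O)C/C(=C/[C@@H](O[Si](C)(C)C(C)(C)C)C=C)C(=O)C(OC)=C
F3 | step 5 | cyclic sodium alkenylalanate of 8 (aluminium on C5 and O7, two 2-methoxyethoxy groups on aluminium) | [Na+].COCCO[Al-]1(OCCOC)O[C@H](CCCCCCCCCCCCC)C/C1=C/[C@@H](O[Si](C)(C)C(C)(C)C)C=C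
F4 | step 2 | racemic 5-(trimethylsilyl)pent-1-en-4-yn-3-ol | C[Si](C)(C)C#CC(O)C=C
F5 | step 2 | (S)-5-(trimethylsilyl)pent-1-en-4-yn-3-ol | C[Si](C)(C)C#C[C@@H](O)C=C
F6 | step 2 | (S)-3-(tert-butyldimethylsilyloxy)-5-(trimethylsilyl)pent-1-en-4-yne | C[Si](C)(C)C#C[C@@H](O[Si](C)(C)C(C)(C)C)C=C
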